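- Count turnovers, not percent: every asked flask holds 417 substrate per catalyst charged, which is c(substrate) over c(free catalyst).

| flask | substrate | gas | free catalyst | temperature | remark | time |
|---|---|---|---|---|---|---|
| amber | 0.050 M | 6.6 mM (held) | 0.080 mM | 35 °C | run made earlier |  |
| grey | 0.050 M | 6.6 mM (held) | 0.18 mM | 70 °C | run made earlier |  |
| dawn | 0.050 M | 6.6 mM (held) | 0.12 mM | 55 °C |  | 5.0 min |
| winter | 0.050 M | 6.6 mM (held) | 0.12 mM | 85 °C |  | 5.0 min |
| midnight | 0.050 M | 6.6 mM (held) | 0.12 mM | 50 °C |  | 5.0 min |
| autumn | 0.050 M | 6.6 mM (held) | 0.12 mM | 70 °C |  | 5.0 min |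
| noon | 0.050 M | 6.6 mM (held) | 0.12 mM | 40 °C |  | 5.0 min |
| dusk | 0.050 M | 6.6 mM (held) | 0.12 mM | 100 °C |  | 5.0 min |

| run | time / min | product / % |
|---|---|---|
| amber | 2.50 | 3 |
| amber | 8.00 | 10 |
| amber | 12.0 | 17 |
| amber | 15.0 | 18 |
| amber | 30.0 | 38 |
| grey | 1.00 | 7 |
| grey | 2.00 | 21 |
| grey | 3.00 | 30 |
| grey | 4.00 | 37 |
| grey | 5.00 | 47 |
| grey | 6.00 | 56 |

(scatter of a reading: 1.5 percentage points)

- all flasks from highest to lowest amount of product, in percent of the substrate charged, at 5.0 min (dawn / winter / midnight / autumn / noon / dusk)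
- the same order at 20 min (dawn / winter / midnight / autumn / noon / dusk)
- the amount of product, in percent of the substrate charged of the flask you put first, at 5.0 min
- the amount of product, in percent of the substrate charged of the flask you put last, at 5.0 min

- at the start none of the gas is in solution

- Grey climbs from 30% at 3.00 min to 56% at 6.00 min: twice the product in twice the time, so the line stays straight as c(substrate) falls, which reads as zero order in substrate.
- I therefore carry one quantity, read at the last point of each run: product made per catalyst charged per minute, 25.9 min⁻¹ in grey, the turnover frequency. Amber gives 7.92 min⁻¹. I assume that rate follows c(free catalyst), which neither run tests alone.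
- Low extreme for dusk: heat above grey's temperature buys nothing, the frequency stays at 25.9 min⁻¹, and dusk reaches 31.1%.
- High extreme for dusk: the frequency keeps rising per degree as it did from amber to grey, reaching 71.7 min⁻¹, with the catalyst intact, and dusk reaches 86.0%.
- I expect dusk between them: heat should lift it off the low extreme, but the straight lines stop at 70 °C, and at that temperature at 6.00 min.
- At grey's frequency autumn needs 16.1 min for its whole charge, less than 20 min, so I hold the hot end of the later order loosely.
- The forecast says dusk > winter > autumn > dawn > midnight > noon at 5.0 min, dusk > winter > autumn > dawn > midnight > noon at 20 min, top 72%, low 11.5%, and warns that “the top range is wide on the low side”. Its top lies below my high extreme, inside my range.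

    coupling partner + catalyst intermediate B → catalyst intermediate C (k = 920 M⁻¹ s⁻¹, Ea = 38.0 kJ mol⁻¹)
    substrate + free catalyst → catalyst intermediate A (k = 120 M⁻¹ s⁻¹, Ea = 46.0 kJ mol⁻¹)
    coupling partner + catalyst intermediate A → spent catalyst (k = 0.120 M⁻¹ s⁻¹, Ea = 45.0 kJ mol⁻¹)
    gas ⇌ coupling partner, rate k4*(csat - [coupling partner]) (kL = 0.0490 s⁻¹)
    catalyst intermediate C → free catalyst + product (k = 9.10 s⁻¹, Ea = 74.0 kJ mol⁻¹)
    catalyst intermediate A ⇌ catalyst intermediate B (K = 0.160, k = 9.20 s⁻¹, Ea = 68.0 kJ mol⁻¹, ΔH = −28.0 kJ mol⁻¹)
    (constants at 70 °C)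

- Dusk gives 44.4% and noon 12.6% at 5.0 min, in the order dusk > winter > autumn > dawn > midnight > noon, and the order at 20 min is winter > autumn > dusk > dawn > midnight > noon. At 5.00 min, dusk holds 41.1% of its catalyst as spent catalyst. Its mean turnover frequency over those minutes is 37.0 min⁻¹. A neighbour of dusk with 0.12 M of substrate shows a lower percentage, 18.9%, yet its mean frequency is 37.8 min⁻¹.

Readings and results stem from a simulated flask from invented constants.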